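The south-east flask cannot be running on a single step, substrate to target. A single first-order step ends with the whole charge as target, but this run holds 32.2 % of its charge at 4.0 min and 31.8 % at 4.8 min, two readings that differ by less than their scatter of 0.004 M.

| setting | south-east | north | north-west | south | north-east |
|---|---|---|---|---|---|
| substrate | 0.400 M | 0.160 M | 0.800 M | 0.400 M | 0.400 M |
| target |  |  |  | 0.200 M |  |
| time |  |  |  |  | 9.6 min |

| run | time / min | [target] / M |
|---|---|---|
| south-east run | 0.80 | 0.046 |
| south-east run | 1.6 | 0.083 |
| south-east run | 2.4 | 0.105 |
| south-east run | 3.2 | 0.120 |
| south-east run | 4.0 | 0.129 |
| south-east run | 4.8 | 0.127 |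
| north run | 0.80 | 0.011 |
| north run | 1.6 | 0.034 |
| north run | 2.4 | 0.049 |
| north run | 3.2 | 0.052 |
| north run | 4.0 | 0.059 |
| north run | 4.8 | 0.061 |
| north-west run | 0.80 | 0.088 |
| north-west run | 1.6 | 0.161 |
| north-west run | 2.4 | 0.195 |
| north-west run | 3.2 | 0.205 |
| north-west run | 4.0 | 0.208 |
| north-west run | 4.8 | 0.202 |
| south run | 0.80 | 0.445 |
| south run | 1.6 | 0.475 |
| south run | 2.4 | 0.475 |
| south run | 3.2 | 0.479 |
| south run | 4.0 | 0.477 |
| south run | 4.8 | 0.480 |

(each reading ± 0.004 M)

1. the exponent of [substrate] in the starting rate at the charge of the south-east run (at the point where two percent of the substrate have become target) (one fixed amount of target, the same in the runs compared)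
2. target in the north-east run at 9.6 min, as a share of the substrate charged
3. which of these the readings show (the substrate is lost by itself / the product speeds the reaction / the product binds the substrate / the product decays)

- Overall: substrate -> target.
- Constant volume, constant temperature.
- An order is taken over about fifteen percent of the charge, up and down.

I build the flask up one step at a time and watch the share of the charge that ends as target. The main step alone gives the whole charge. Now I add a loss of substrate. At the last reading the share is 38.1 % in the north run, 31.8 % in the south-east run and 25.2 % in the north-west run. Two first-order steps side by side give the same share at any charge, so I take this loss to be of higher order. Then I add the last step, target speeding its own formation, or autocatalysis. The south run starts with target at half its substrate charge, and its first reading already shows a gain of 61.2 % of the charge, more than the south-east run's 11.5 %. Bound substrate does not do that. The first readings of the north-west and south-east runs give a rough order of 0.936.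

The north-east flask has the south-east charge and runs to 9.6 min. My first answer is the mean of the last two south-east readings, 32.0 %. I put that back. The gap to it is 5.8 percentage points at 2.4 min and 2 points at 3.2 min, so the gap shrinks by a factor 0.348 per reading. At that pace the last two readings still lie 0.47 points short on average. That gives the kept share, the target gained at the end of a run as a fraction of its charge: 32.5 %.

The forecast puts the share at 32.3 % (31 % to 33.8 %) and the exponent at 1.1 (0.85 to 1.5), higher than my rough order, and it names the product speeds the reaction, saying “The south run is decisive”.

The north-east flask gives 33.2 %, 0.70 points above my kept share. The exponent is 1.0, and the answer to the third question is that the product speeds the reaction.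

    substrate → target (0.1278 min⁻¹)
    2 substrate → side product (2.448 L mol⁻¹ min⁻¹)
    substrate + target → 2 target (6.360 L mol⁻¹ min⁻¹)

At the same small amount of target made, the south run's rate is 0.55 M min⁻¹ against 0.054 M min⁻¹ in the south-east run, ten times as much. The north-west run's last two readings give a kept share of 25.6 %, against 32.5 % for the south-east charge.

(The data were generated by integration on assumed constants; scatter was added.)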